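**Plan**

1. Cuts: the ester C–O between the C1 CH2O and the ring-B acid; in the lactone half the exocyclic C1=CH2 (as diol precursor), the C5–C6 and C1–C2 bonds of ring A, and the C2–C3 bond of ring L; in the acid the acrylate unit (by allylic transposition of a Baylis–Hillman-type adduct) and the C1'–vinyl bond to cryptone.
2. Forward: ring L is made first by ring expansion of a dioxolane (step 10); ring A is annulated onto C2 and C5 (steps 11–14); C1 is oxygenated (steps 15–18); the ring-B acid (steps 19–29) is joined last (steps 30–32).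
3. Enabling feature: ring L reads C(=O)–O–CH2–Cα=Cβ–C3–C2, a γ,δ-unsaturated seven-membered lactone with the ring CH2O on Cα cis to C3, which is the retron of a [3,3] shift of a 2-methylidene-4-alkenyl-1,3-dioxolane.
4. Stereochemistry: C4 from an organocatalytic α-hydroxymethylation; the dioxolane quaternary carbon from a Sharpless epoxidation and relayed to C3 in step 10; C2 by equilibration to the trans ring fusion; C1 by equatorial osmylation; C6' from an organocatalytic Michael addition, C1' from a trans cuprate addition, the acrylate E geometry from a thermodynamic acetate transposition.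
5. Labels: ring A = C1 (carbinol), C2 (lactone α-carbon), C3 (ring fusion), C4 (isopropyl), C5, C6; ring-B carbons are primed (C1' carries the acrylate, C6' the isopropyl group).

Key step: step 10

Remark on the chemistry: C2 is a mixture of epimers and enol in 17–19; from 20 on it is written as the trans-fused epimer expected at equilibrium (both ring bonds equatorial).

**Route**

Step 1
Reactants: 1 3-methylbutanal; 2 formaldehyde
Product: 3 (2S)-2-(hydroxymethyl)-3-methylbutanal
Conditions: (R)-α,α-diphenylprolinol trimethylsilyl ether (10 mol%), 37% aq. HCHO, pH 7 phosphate buffer, toluene, rt; crude product used at once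
Reagents that add atoms: none
Why: Enamine-mediated organocatalytic α-hydroxymethylation; the bulky silyloxydiphenylmethyl group of the (R)-catalyst shields one face of the E-enamine, so formaldehyde should add to the other face and set the (S) centre that becomes C4.

Step 2
Reactants: 3 (2S)-2-(hydroxymethyl)-3-methylbutanal
Product: 4 (2S)-3-methyl-2-({[tri(propan-2-yl)silyl]oxy}methyl)butanal
Conditions: i-Pr3SiOSO2CF3, 2,6-lutidine, CH2Cl2, −78 °C
Reagents that add atoms: triisopropylsilyl trifluoromethanesulfonate, CC(C)[Si](OS(=O)(=O)C(F)(F)F)(C(C)C)C(C)C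
Why: Silylation of the primary alcohol with a silyl triflate and a hindered base at low temperature should outrun epimerisation or β-elimination of the α-branched aldehyde; the triisopropylsilyl ether is chosen to survive the alkoxide of step 6 and the acid of step 8.

Step 3
Reactants: 4 (2S)-3-methyl-2-({[tri(propan-2-yl)silyl]oxy}methyl)butanal
Product: 5 2-[(1E,3R)-4-methyl-3-({[tri(propan-2-yl)silyl]oxy}methyl)pent-1-en-1-yl]-4,4,5,5-tetramethyl-1,3,2-dioxaborolane
Conditions: CrCl2, Cl2CHB(pinacolato), LiI, THF, rt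
Reagents that add atoms: 2-(dichloromethyl)-4,4,5,5-tetramethyl-1,3,2-dioxaborolane, ClC(Cl)B1OC(C)(C)C(C)(C)O1
Why: Takai–Utimoto boryl olefination; the geminal dichromium reagent adds to the aldehyde and eliminates to the E-alkenylboronate under nearly neutral conditions that should leave the α-stereocentre untouched.

Step 4
Reactants: 5 the (E)-alkenylboronate; 6 2-bromoprop-2-en-1-ol
Product: 7 (3E,5R)-6-methyl-2-methylidene-5-({[tri(propan-2-yl)silyl]oxy}methyl)hept-3-en-1-ol
Conditions: Pd(PPh3)4 (5 mol%), aq. K3PO4, THF, 60 °C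
Reagents that add atoms: none
Why: Suzuki–Miyaura coupling of an alkenylboronate with a 1,1-disubstituted vinyl bromide proceeds with retention of the E geometry and tolerates the free allylic hydroxyl.

Step 5
Reactants: 7 the dienol
Product: 8 {(2R)-2-[(1E,3R)-4-methyl-3-({[tri(propan-2-yl)silyl]oxy}methyl)pent-1-en-1-yl]oxiran-2-yl}methanol
Conditions: Ti(OiPr)4 (10 mol%), D-(−)-diisopropyl tartrate (12 mol%), t-BuOOH, 4 Å molecular sieves, CH2Cl2, −20 °C
Reagents that add atoms: tert-butyl hydroperoxide, CC(C)(C)OO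
Why: Sharpless asymmetric epoxidation touches only the allylic (not the homoallylic) alkene, and with the D-tartrate the usual face rule for a 2-substituted allylic alcohol predicts the (2R) epoxide, which fixes the future quaternary carbon.

Step 6
Reactants: 8 the epoxy alcohol
Product: 9 (2R,3E,5R)-2-{[(4-methoxyphenyl)methoxy]methyl}-6-methyl-5-({[tri(propan-2-yl)silyl]oxy}methyl)hept-3-ene-1,2-diol
Conditions: 4-methoxybenzyl alcohol (5 equiv), NaH (0.3 equiv), DMF, 50 °C
Reagents that add atoms: 4-methoxybenzyl alcohol, COc1ccc(CO)cc1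
Why: Alkoxide opening (SN2) of the 2,2-disubstituted epoxide at its unhindered CH2; a Payne rearrangement of this epoxy alcohol is degenerate and leads to the same diol, so the quaternary configuration is kept.

Step 7
Reactants: 10 diphenyl diselenide; 11 2-bromo-1,1-diethoxyethane
Product: 12 [(2,2-diethoxyethyl)selanyl]benzene
Conditions: NaBH4, EtOH, 0 °C; then 11, reflux
Reagents that add atoms: none
Why: Borohydride reduction of the diselenide gives the selenolate, which displaces the primary bromide (SN2).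

Step 8
Reactants: 9 the diol; 12 [(2,2-diethoxyethyl)selanyl]benzene
Product: 13 (4S)-4-{[(4-methoxyphenyl)methoxy]methyl}-4-[(1E,3R)-4-methyl-3-({[tri(propan-2-yl)silyl]oxy}methyl)pent-1-en-1-yl]-2-[(phenylselanyl)methyl]-1,3-dioxolane (both C2 epimers)
Conditions: pyridinium p-toluenesulfonate (10 mol%), toluene, 80 °C, EtOH distilled off
Reagents that add atoms: none
Why: Acid-catalysed transacetalisation of the 1,2-diol; the acetal carbon need not be controlled because it becomes sp2 in step 10.

Step 9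
Reactants: 13 the selenoacetal
Product: 14 the selenoxide of 13, (4S)-2-[(benzeneseleninyl)methyl]-4-{[(4-methoxyphenyl)methoxy]methyl}-4-[(1E,3R)-4-methyl-3-({[tri(propan-2-yl)silyl]oxy}methyl)pent-1-en-1-yl]-1,3-dioxolane
Conditions: NaIO4, NaHCO3, MeOH–H2O, 0 °C → rt
Reagents that add atoms: sodium periodate, [Na+].[O-]I(=O)(=O)=O
Why: Chemoselective oxidation of the selenide to the selenoxide; its only β-hydrogen is the acetal C–H, so it should be stable at room temperature.

Step 10
Reactants: 14 the selenoxide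
Product: 16 (4R)-6-{[(4-methoxyphenyl)methoxy]methyl}-4-[(2R)-3-methyl-1-{[tri(propan-2-yl)silyl]oxy}butan-2-yl]-4,7-dihydrooxepin-2(3H)-one, via ketene acetal 15 (not isolated)
Conditions: DBU (3 equiv), degassed xylene, 140 °C
Reagents that add atoms: none
Why: Heating drives syn-elimination of PhSeOH from 14 toward its only β-hydrogen, the acetal C–H, and the resulting ketene acetal 15 is an allyl vinyl ether (CH2=C–O–C–CH=CH) that undergoes a [3,3]-sigmatropic Claisen shift, forming C2–C3 and breaking the tertiary allylic C–O bond. The closest known reaction type is the Claisen ring expansion of 2-methylidene-4-vinyl-1,3-dioxolanes, made by selenoxide elimination, to seven-membered γ,δ-unsaturated lactones. Ring L closes by this two-atom ring expansion through a bicyclic, chair-like six-atom array in which the O–CH2 bridge of the dioxolane spans the ketene-acetal carbon and the carbinol carbon, which is also why the new ring alkene is cis and the ring CH2O ends on Cα cis to C3. C3 is set by chirality transfer from the (4S) quaternary carbon: the bridge admits only the chair array, and in it the E-alkene holds the C4 side arm equatorial, so the new bond forms on one face of the alkene terminus. The step needs elimination before any hydrolysis of the acetal and a clean E-alkene; the dry basic medium (DBU takes up PhSeOH) and the geometry fixed in step 3 should secure both, and the quaternary stereocentre is consumed.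

Step 11
Reactants: 16 the oxepinone
Product: 17 (4R)-3-acetyl-6-{[(4-methoxyphenyl)methoxy]methyl}-4-[(2R)-3-methyl-1-{[tri(propan-2-yl)silyl]oxy}butan-2-yl]-4,7-dihydrooxepin-2(3H)-one (C3 epimers and enol)
Conditions: LiN(i-Pr)2 (1.2 equiv), THF, −78 °C; MeC(O)N(OMe)Me, −78 → −20 °C; aq. NH4Cl
Reagents that add atoms: N-methoxy-N-methylacetamide, CC(=O)N(C)OC
Why: C-acylation of the lactone lithium enolate with a Weinreb amide (Claisen-type condensation) stops at the chelated tetrahedral adduct, so the more acidic β-keto lactone is released only on work-up.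

Step 12
Reactants: 17 the acetyl lactone
Product: 18 (4R)-3-acetyl-4-[(2R)-1-hydroxy-3-methylbutan-2-yl]-6-{[(4-methoxyphenyl)methoxy]methyl}-4,7-dihydrooxepin-2(3H)-one
Conditions: HF·pyridine, pyridine, THF, 0 °C → rt; product used at once
Reagents that add atoms: none
Why: Fluoride-mediated Si–O cleavage under buffered conditions that spare the β-keto lactone and the PMB ether; immediate use limits exchange of the free hydroxyl with the lactone.

Step 13
Reactants: 18 the primary alcohol
Product: 19 (4S)-3-acetyl-4-[(2R)-1-iodo-3-methylbutan-2-yl]-6-{[(4-methoxyphenyl)methoxy]methyl}-4,7-dihydrooxepin-2(3H)-one (same spatial arrangement as 18)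
Conditions: I2, PPh3, imidazole, CH2Cl2, 0 °C
Reagents that add atoms: iodine, II
Why: Appel-type (Garegg–Samuelsson) iodination, an SN2 displacement at the primary carbon via the alkoxyphosphonium salt.

Step 14
Reactants: 19 the iodide
Product: 20 (5aS,6R,9aS)-4-{[(4-methoxyphenyl)methoxy]methyl}-6-(propan-2-yl)-5a,6,7,8-tetrahydro-2-benzoxepine-1,9(3H,9aH)-dione
Conditions: LiN(i-Pr)2 (2.3 equiv), THF, −78 → 0 °C; aq. NH4Cl
Reagents that add atoms: none
Why: Huckin–Weiler dianion alkylation; the γ-carbon (acetyl CH3, future C6) of the β-keto lactone dianion displaces the primary iodide intramolecularly in a 6-(enolendo)-exo-tet closure of ring A, and C2 should settle through the enol to the trans-fused keto form.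

Step 15
Reactants: 20 the bicyclic keto lactone
Product: 22 (5aS,6R,9aS)-4-{[(4-methoxyphenyl)methoxy]methyl}-9-methylidene-6-(propan-2-yl)-5a,6,7,8,9,9a-hexahydro-2-benzoxepin-1(3H)-one, via silyl carbinol 21 (not isolated)
Conditions: Me3SiCH2MgCl (3 equiv), CeCl3 (3 equiv), THF, −78 → −20 °C; then HF·pyridine, THF, 0 °C → rt
Reagents that add atoms: (trimethylsilyl)methylmagnesium chloride, C[Si](C)(C)C[Mg]Cl
Why: Cerium-mediated Peterson methylenation; the weakly basic organocerium reagent is known to add to the ketone of 1,3-dicarbonyl compounds, and acid-promoted anti-elimination of the β-hydroxysilane places the alkene only at C1=CH2, so the C2–H is not involved.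

Step 16
Reactants: 22 the methylidene lactone
Product: 23 (5aS,6R,9aS)-4-(hydroxymethyl)-9-methylidene-6-(propan-2-yl)-5a,6,7,8,9,9a-hexahydro-2-benzoxepin-1(3H)-one
Conditions: DDQ, CH2Cl2–pH 7 buffer, 0 °C
Reagents that add atoms: none
Why: Oxidative cleavage of the PMB ether at its electron-rich benzylic position; the freed hydroxymethyl is trans to C3 across Cα=Cβ and cannot reach the lactone carbonyl.

Step 17
Reactants: 23 the allylic alcohol
Product: 24 (5aS,6R,9aS)-9-methylidene-1-oxo-6-(propan-2-yl)-1,3,5a,6,7,8,9,9a-octahydro-2-benzoxepine-4-carbaldehyde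
Conditions: MnO2 (excess), CH2Cl2, rt
Reagents that add atoms: none
Why: Selective oxidation of the primary allylic alcohol to the enal, which also makes the ring-L alkene electron-poor ahead of the osmylation.

Step 18
Reactants: 24 the enal
Product: 25 cyclic phenylboronate of (5aS,6R,9S,9aS)-9-hydroxy-9-(hydroxymethyl)-1-oxo-6-(propan-2-yl)-1,3,5a,6,7,8,9,9a-octahydro-2-benzoxepine-4-carbaldehyde (spiro 2-phenyl-1,3,2-dioxaborolane at C9)
Conditions: OsO4 (5 mol%), N-methylmorpholine N-oxide, PhB(OH)2, CH2Cl2, rt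
Reagents that add atoms: N-methylmorpholine N-oxide, C[N+]1([O-])CCOCC1; phenylboronic acid, OB(O)c1ccccc1
Why: Osmium-catalysed syn-dihydroxylation with boronate capture (Narasaka conditions); OsO4 should take the electron-rich exocyclic alkene rather than the enal and approach along the equatorial direction, away from the axial hydrogens at C3 and C5, giving the equatorial C1–O and axial CH2O of the target, while capture as the boronate keeps the primary hydroxyl from attacking the lactone carbonyl.

Step 19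
Reactants: 1 3-methylbutanal; 26 but-3-en-2-one
Product: 27 (2S)-5-oxo-2-(propan-2-yl)hexanal
Conditions: (S)-α,α-diphenylprolinol methyl ether (5 mol%), ethyl 3,4-dihydroxybenzoate (20 mol%), neat, 4 °C
Reagents that add atoms: none
Why: Organocatalytic enamine Michael addition to the enone; the (S)-catalyst shields one enamine face and should give the (S) centre that becomes C6'.

Step 20
Reactants: 27 the keto aldehyde
Product: 28 (4S)-4-(propan-2-yl)cyclohex-2-en-1-one
Conditions: KOH (aq., cat.), n-Bu4NOH (cat.), Et2O–THF, reflux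
Reagents that add atoms: none
Why: Intramolecular aldol condensation (the second half of a Robinson-type annulation) of the methyl ketone onto the aldehyde; C4 is not enolisable toward the new enone under these conditions.

Step 21
Reactants: 28 (4S)-4-(propan-2-yl)cyclohex-2-en-1-one
Product: 29 (3S,4S)-3-ethenyl-4-(propan-2-yl)cyclohex-1-en-1-yl trifluoromethanesulfonate
Conditions: CH2=CHMgBr, CuBr·SMe2 (10 mol%), THF, −78 °C; then N-(5-chloropyridin-2-yl)bis(trifluoromethanesulfonimide), −78 → 0 °C
Reagents that add atoms: vinylmagnesium bromide, C=C[Mg]Br; N-(5-chloropyridin-2-yl)bis(trifluoromethanesulfonimide), O=S(=O)(N(c1ccc(Cl)cn1)S(=O)(=O)C(F)(F)F)C(F)(F)F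
Why: Copper-catalysed conjugate addition occurs trans to the C4 isopropyl group and sets C1'; O-triflation of the regiodefined enolate fixes the alkene at C2'=C3'.

Step 22
Reactants: 29 the vinyl enol triflate
Product: 30 (3S,4S)-3-formyl-4-(propan-2-yl)cyclohex-1-en-1-yl trifluoromethanesulfonate
Conditions: OsO4 (2 mol%), NaIO4, 2,6-lutidine, dioxane–H2O, rt
Reagents that add atoms: sodium periodate, [Na+].[O-]I(=O)(=O)=O
Why: Lemieux–Johnson cleavage of the monosubstituted alkene; the electron-poor enol triflate alkene should not be osmylated, and the trans aldehyde is the stable epimer.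

Step 23
Reactants: 30 the aldehyde; 31 methyl prop-2-ynoate
Product: 32 methyl 2-{hydroxy[(1S,6S)-6-(propan-2-yl)-3-{[(trifluoromethyl)sulfonyl]oxy}cyclohex-2-en-1-yl]methyl}prop-2-enoate (both carbinol epimers)
Conditions: 31, i-Bu2AlH, N-methylmorpholine N-oxide, THF, 0 °C; then 30, 0 °C → rt
Reagents that add atoms: none
Why: Vinylalumination (a Morita–Baylis–Hillman-type addition); hydroalumination of the propiolate gives the α-aluminoacrylate, which adds to the hindered aldehyde without amine catalysis; the carbinol centre is lost in step 26.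

Step 24
Reactants: 32 the hydroxy acrylate triflate
Product: 33 methyl 2-{hydroxy[(1S,6S)-3-(hydroxymethyl)-6-(propan-2-yl)cyclohex-2-en-1-yl]methyl}prop-2-enoate
Conditions: Bu3SnCH2OH, Pd(PPh3)4 (5 mol%), LiCl, dioxane, 90 °C
Reagents that add atoms: (tributylstannyl)methanol, CCCC[Sn](CCCC)(CCCC)CO
Why: Stille coupling of the enol triflate with the hydroxymethylstannane installs the ring CH2OH directly; it is run before any allylic acetate is present.

Step 25
Reactants: 33 the diol
Product: 34 methyl 2-{(acetyloxy)[(1S,6S)-3-[(acetyloxy)methyl]-6-(propan-2-yl)cyclohex-2-en-1-yl]methyl}prop-2-enoate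
Conditions: Ac2O, pyridine, 4-(dimethylamino)pyridine (cat.), CH2Cl2, 0 °C → rt
Reagents that add atoms: acetic anhydride, CC(=O)OC(C)=O
Why: Standard acetylation of both hydroxyls; the secondary acetate is now an activated Baylis–Hillman acetate.

Step 26
Reactants: 34 the diacetate
Product: 35 methyl (2E)-2-[(acetyloxy)methyl]-3-{(1S,6S)-3-[(acetyloxy)methyl]-6-(propan-2-yl)cyclohex-2-en-1-yl}prop-2-enoate
Conditions: DABCO (20 mol%), THF, 40 °C
Reagents that add atoms: none
Why: Amine-catalysed 1,3-acetate transposition (SN2' by DABCO, then SN2' return of acetate) of the Baylis–Hillman acetate gives the thermodynamically favoured E-trisubstituted enoate, with the ester trans to the ring; the unactivated ring acetate is not affected.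

Step 27
Reactants: 35 the rearranged diacetate
Product: 36 (2E)-2-(hydroxymethyl)-3-[(1S,6S)-3-(hydroxymethyl)-6-(propan-2-yl)cyclohex-2-en-1-yl]prop-2-enoic acid
Conditions: LiOH, THF–MeOH–H2O, 0 °C → rt; then aq. HCl to pH 3
Reagents that add atoms: lithium hydroxide, [Li+].[OH-]
Why: Saponification of the methyl ester and both acetates; the alkene geometry is not at risk once the carboxylate has formed.

Step 28
Reactants: 36 the dihydroxy acid
Product: 38 (2E)-2-({[tert-butyl(dimethyl)silyl]oxy}methyl)-3-[(1S,6S)-3-({[tert-butyl(dimethyl)silyl]oxy}methyl)-6-(propan-2-yl)cyclohex-2-en-1-yl]prop-2-enoic acid, via silyl ester 37 (not isolated)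
Conditions: t-BuMe2SiCl, imidazole, DMF, rt; then K2CO3, MeOH–THF–H2O, 0 °C; pH 5 buffer
Reagents that add atoms: tert-butyldimethylsilyl chloride, CC(C)(C)[Si](C)(C)Cl
Why: Exhaustive silylation followed by selective mild cleavage of the much more labile silyl ester leaves the two primary silyl ethers.

Step 29
Reactants: 38 the bis-silyl acid
Product: 39 (2E)-2-({[tert-butyl(dimethyl)silyl]oxy}methyl)-3-[(1S,6S)-3-({[tert-butyl(dimethyl)silyl]oxy}methyl)-6-(propan-2-yl)cyclohex-2-en-1-yl]prop-2-enoyl chloride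
Conditions: 1-chloro-N,N,2-trimethylprop-1-en-1-amine, CH2Cl2, 0 °C; used crude
Reagents that add atoms: 1-chloro-N,N,2-trimethylprop-1-en-1-amine, CC(C)=C(Cl)N(C)C
Why: The Ghosez reagent converts the acid into the acyl chloride under neutral conditions that spare the silyl ethers.

Step 30
Reactants: 25 the spiro phenylboronate; 39 the acyl chloride
Product: 41 the C1 (benzoxepine C9) hydroxy ester: (5aS,6R,9S,9aS)-9-hydroxy-9-(acyloxymethyl)-1-oxo-6-(propan-2-yl)-1,3,5a,6,7,8,9,9a-octahydro-2-benzoxepine-4-carbaldehyde carrying the acyl group of 38 on the primary oxygen, via diol 40 (not isolated)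
Conditions: 25, 30% aq. H2O2, pH 7 phosphate buffer, THF, 0 °C, short contact, cold extractive work-up; then 39, pyridine, CH2Cl2, −20 → 0 °C
Reagents that add atoms: none
Why: Oxidative cleavage of the aryl–boron bond frees the diol under neutral conditions, and immediate acylation with the acid chloride should take the primary hydroxyl selectively (the tertiary one is too hindered) before it can attack the lactone carbonyl.

Step 31
Reactants: 41 the enal ester
Product: 42 the corresponding 4-carboxylic acid (bis-silyl ether of the target)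
Conditions: NaClO2, NaH2PO4, 2-methylbut-2-ene, t-BuOH–H2O, 0 °C → rt
Reagents that add atoms: sodium chlorite, [Na+].[O-]Cl=O
Why: Pinnick (Lindgren–Kraus) oxidation converts the enal into the conjugated acid without touching alkenes, silyl ethers, the esters or the tertiary alcohol; the scavenger removes HOCl.

Step 32
Reactants: 42 the bis-silyl acid
Product: 43 the target, (5aS,6R,9S,9aS)-9-hydroxy-9-({[(2E)-2-(hydroxymethyl)-3-[(1S,6S)-3-(hydroxymethyl)-6-(propan-2-yl)cyclohex-2-en-1-yl]prop-2-enoyl]oxy}methyl)-1-oxo-6-(propan-2-yl)-1,3,5a,6,7,8,9,9a-octahydro-2-benzoxepine-4-carboxylic acid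
Conditions: HF·pyridine, pyridine, THF, 0 °C → rt
Reagents that add atoms: none
Why: Buffered fluoride removes the two primary allylic silyl ethers under mildly acidic conditions that avoid base-induced retro-aldol, acyl migration or allylic displacement in the product.

**Compound list**

1 | 3-methylbutanal | CC(C)CC=O | starting material
2 | formaldehyde | C=O | starting material
3 | (2S)-2-(hydroxymethyl)-3-methylbutanal | O=C[C@@H](C(C)C)CO | intermediate
4 | (2S)-3-methyl-2-({[tri(propan-2-yl)silyl]oxy}methyl)butanal | O=C[C@@H](C(C)C)CO[Si](C(C)C)(C(C)C)C(C)C | intermediate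
5 | 2-[(1E,3R)-4-methyl-3-({[tri(propan-2-yl)silyl]oxy}methyl)pent-1-en-1-yl]-4,4,5,5-tetramethyl-1,3,2-dioxaborolane | CC1(C)OB(/C=C/[C@@H](C(C)C)CO[Si](C(C)C)(C(C)C)C(C)C)OC1(C)C | intermediate
6 | 2-bromoprop-2-en-1-ol | C=C(Br)CO | starting material
7 | (3E,5R)-6-methyl-2-methylidene-5-({[tri(propan-2-yl)silyl]oxy}methyl)hept-3-en-1-ol | C=C(CO)/C=C/[C@@H](C(C)C)CO[Si](C(C)C)(C(C)C)C(C)C | intermediate
8 | {(2R)-2-[(1E,3R)-4-methyl-3-({[tri(propan-2-yl)silyl]oxy}methyl)pent-1-en-1-yl]oxiran-2-yl}methanol | OC[C@]1(/C=C/[C@@H](C(C)C)CO[Si](C(C)C)(C(C)C)C(C)C)CO1 | intermediate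
9 | (2R,3E,5R)-2-{[(4-methoxyphenyl)methoxy]methyl}-6-methyl-5-({[tri(propan-2-yl)silyl]oxy}methyl)hept-3-ene-1,2-diol | OC[C@@](O)(COCc1ccc(OC)cc1)/C=C/[C@@H](C(C)C)CO[Si](C(C)C)(C(C)C)C(C)C | intermediate
10 | diphenyl diselenide | c1ccc(cc1)[Se][Se]c1ccccc1 | starting material
11 | 2-bromo-1,1-diethoxyethane (bromoacetaldehyde diethyl acetal) | CCOC(CBr)OCC | starting material
12 | [(2,2-diethoxyethyl)selanyl]benzene | CCOC(C[Se]c1ccccc1)OCC | intermediate
13 | (4S)-4-{[(4-methoxyphenyl)methoxy]methyl}-4-[(1E,3R)-4-methyl-3-({[tri(propan-2-yl)silyl]oxy}methyl)pent-1-en-1-yl]-2-[(phenylselanyl)methyl]-1,3-dioxolane (C2 epimers) | C(C1OC[C@@](COCc2ccc(OC)cc2)(/C=C/[C@@H](C(C)C)CO[Si](C(C)C)(C(C)C)C(C)C)O1)[Se]c1ccccc1 | intermediate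
14 | selenoxide of 13 (2-[(benzeneseleninyl)methyl] compound) | O=[Se](CC1OC[C@@](COCc2ccc(OC)cc2)(/C=C/[C@@H](C(C)C)CO[Si](C(C)C)(C(C)C)C(C)C)O1)c1ccccc1 | intermediate
15 | (4S)-4-{[(4-methoxyphenyl)methoxy]methyl}-4-[(1E,3R)-4-methyl-3-({[tri(propan-2-yl)silyl]oxy}methyl)pent-1-en-1-yl]-2-methylidene-1,3-dioxolane (ketene acetal, not isolated) | C=C1OC[C@@](COCc2ccc(OC)cc2)(/C=C/[C@@H](C(C)C)CO[Si](C(C)C)(C(C)C)C(C)C)O1 | intermediate
16 | (4R)-6-{[(4-methoxyphenyl)methoxy]methyl}-4-[(2R)-3-methyl-1-{[tri(propan-2-yl)silyl]oxy}butan-2-yl]-4,7-dihydrooxepin-2(3H)-one | O=C1OCC(COCc2ccc(OC)cc2)=C[C@H]([C@@H](C(C)C)CO[Si](C(C)C)(C(C)C)C(C)C)C1 | intermediate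
17 | (4R)-3-acetyl-6-{[(4-methoxyphenyl)methoxy]methyl}-4-[(2R)-3-methyl-1-{[tri(propan-2-yl)silyl]oxy}butan-2-yl]-4,7-dihydrooxepin-2(3H)-one (C3 epimers, enol) | O=C1OCC(COCc2ccc(OC)cc2)=C[C@H]([C@@H](C(C)C)CO[Si](C(C)C)(C(C)C)C(C)C)C1C(C)=O | intermediate
18 | (4R)-3-acetyl-4-[(2R)-1-hydroxy-3-methylbutan-2-yl]-6-{[(4-methoxyphenyl)methoxy]methyl}-4,7-dihydrooxepin-2(3H)-one | O=C1OCC(COCc2ccc(OC)cc2)=C[C@H]([C@@H](C(C)C)CO)C1C(C)=O | intermediate
19 | (4S)-3-acetyl-4-[(2R)-1-iodo-3-methylbutan-2-yl]-6-{[(4-methoxyphenyl)methoxy]methyl}-4,7-dihydrooxepin-2(3H)-one | O=C1OCC(COCc2ccc(OC)cc2)=C[C@H]([C@@H](C(C)C)CI)C1C(C)=O | intermediate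
20 | (5aS,6R,9aS)-4-{[(4-methoxyphenyl)methoxy]methyl}-6-(propan-2-yl)-5a,6,7,8-tetrahydro-2-benzoxepine-1,9(3H,9aH)-dione | CC(C)[C@H]1CCC(=O)[C@H]2C(=O)OCC(COCc3ccc(OC)cc3)=C[C@H]12 | intermediate
21 | 9-hydroxy-9-[(trimethylsilyl)methyl] adduct of 20 (C9 epimers, not isolated) | CC(C)[C@H]1CCC(O)(C[Si](C)(C)C)[C@H]2C(=O)OCC(COCc3ccc(OC)cc3)=C[C@H]12 | intermediate
22 | (5aS,6R,9aS)-4-{[(4-methoxyphenyl)methoxy]methyl}-9-methylidene-6-(propan-2-yl)-5a,6,7,8,9,9a-hexahydro-2-benzoxepin-1(3H)-one | CC(C)[C@H]1CCC(=C)[C@H]2C(=O)OCC(COCc3ccc(OC)cc3)=C[C@H]12 | intermediate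
23 | (5aS,6R,9aS)-4-(hydroxymethyl)-9-methylidene-6-(propan-2-yl)-5a,6,7,8,9,9a-hexahydro-2-benzoxepin-1(3H)-one | CC(C)[C@H]1CCC(=C)[C@H]2C(=O)OCC(CO)=C[C@H]12 | intermediate
24 | (5aS,6R,9aS)-9-methylidene-1-oxo-6-(propan-2-yl)-1,3,5a,6,7,8,9,9a-octahydro-2-benzoxepine-4-carbaldehyde | CC(C)[C@H]1CCC(=C)[C@H]2C(=O)OCC(C=O)=C[C@H]12 | intermediate
25 | cyclic phenylboronate of (5aS,6R,9S,9aS)-9-hydroxy-9-(hydroxymethyl)-1-oxo-6-(propan-2-yl)-1,3,5a,6,7,8,9,9a-octahydro-2-benzoxepine-4-carbaldehyde | CC(C)[C@H]1CC[C@@]3(COB(c4ccccc4)O3)[C@H]2C(=O)OCC(C=O)=C[C@H]12 | intermediate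
26 | but-3-en-2-one | CC(=O)C=C | starting material
27 | (2S)-5-oxo-2-(propan-2-yl)hexanal | CC(C)[C@@H](C=O)CCC(C)=O | intermediate
28 | (4S)-4-(propan-2-yl)cyclohex-2-en-1-one | CC(C)[C@@H]1CCC(=O)C=C1 | intermediate
29 | (3S,4S)-3-ethenyl-4-(propan-2-yl)cyclohex-1-en-1-yl trifluoromethanesulfonate | C=C[C@@H]1C=C(OS(=O)(=O)C(F)(F)F)CC[C@H]1C(C)C | intermediate
30 | (3S,4S)-3-formyl-4-(propan-2-yl)cyclohex-1-en-1-yl trifluoromethanesulfonate | O=C[C@@H]1C=C(OS(=O)(=O)C(F)(F)F)CC[C@H]1C(C)C | intermediate
31 | methyl prop-2-ynoate | C#CC(=O)OC | starting material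
32 | methyl 2-{hydroxy[(1S,6S)-6-(propan-2-yl)-3-{[(trifluoromethyl)sulfonyl]oxy}cyclohex-2-en-1-yl]methyl}prop-2-enoate (carbinol epimers) | C=C(C(=O)OC)C(O)[C@@H]1C=C(OS(=O)(=O)C(F)(F)F)CC[C@H]1C(C)C | intermediate
33 | methyl 2-{hydroxy[(1S,6S)-3-(hydroxymethyl)-6-(propan-2-yl)cyclohex-2-en-1-yl]methyl}prop-2-enoate | C=C(C(=O)OC)C(O)[C@@H]1C=C(CO)CC[C@H]1C(C)C | intermediate
34 | methyl 2-{(acetyloxy)[(1S,6S)-3-[(acetyloxy)methyl]-6-(propan-2-yl)cyclohex-2-en-1-yl]methyl}prop-2-enoate | C=C(C(=O)OC)C(OC(C)=O)[C@@H]1C=C(COC(C)=O)CC[C@H]1C(C)C | intermediate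
35 | methyl (2E)-2-[(acetyloxy)methyl]-3-{(1S,6S)-3-[(acetyloxy)methyl]-6-(propan-2-yl)cyclohex-2-en-1-yl}prop-2-enoate | COC(=O)/C(=C/[C@@H]1C=C(COC(C)=O)CC[C@H]1C(C)C)COC(C)=O | intermediate
36 | (2E)-2-(hydroxymethyl)-3-[(1S,6S)-3-(hydroxymethyl)-6-(propan-2-yl)cyclohex-2-en-1-yl]prop-2-enoic acid | OC(=O)/C(=C/[C@@H]1C=C(CO)CC[C@H]1C(C)C)CO | intermediate
37 | tert-butyl(dimethyl)silyl ester of 38 (not isolated) | CC(C)(C)[Si](C)(C)OC(=O)/C(=C/[C@@H]1C=C(CO[Si](C)(C)C(C)(C)C)CC[C@H]1C(C)C)CO[Si](C)(C)C(C)(C)C | intermediate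
38 | (2E)-2-({[tert-butyl(dimethyl)silyl]oxy}methyl)-3-[(1S,6S)-3-({[tert-butyl(dimethyl)silyl]oxy}methyl)-6-(propan-2-yl)cyclohex-2-en-1-yl]prop-2-enoic acid | OC(=O)/C(=C/[C@@H]1C=C(CO[Si](C)(C)C(C)(C)C)CC[C@H]1C(C)C)CO[Si](C)(C)C(C)(C)C | intermediate
39 | acyl chloride of 38 | ClC(=O)/C(=C/[C@@H]1C=C(CO[Si](C)(C)C(C)(C)C)CC[C@H]1C(C)C)CO[Si](C)(C)C(C)(C)C | intermediate
40 | (5aS,6R,9S,9aS)-9-hydroxy-9-(hydroxymethyl)-1-oxo-6-(propan-2-yl)-1,3,5a,6,7,8,9,9a-octahydro-2-benzoxepine-4-carbaldehyde (not isolated) | CC(C)[C@H]1CC[C@@](O)(CO)[C@H]2C(=O)OCC(C=O)=C[C@H]12 | intermediate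
41 | ester of the primary hydroxyl of 40 with acid 38 (4-carbaldehyde, bis-silyl ether) | CC(C)[C@H]1CC[C@@](O)(COC(=O)/C(=C/[C@@H]3C=C(CO[Si](C)(C)C(C)(C)C)CC[C@H]3C(C)C)CO[Si](C)(C)C(C)(C)C)[C@H]2C(=O)OCC(C=O)=C[C@H]12 | intermediate
42 | 4-carboxylic acid corresponding to 41 (bis-silyl ether of the target) | CC(C)[C@H]1CC[C@@](O)(COC(=O)/C(=C/[C@@H]3C=C(CO[Si](C)(C)C(C)(C)C)CC[C@H]3C(C)C)CO[Si](C)(C)C(C)(C)C)[C@H]2C(=O)OCC(C(=O)O)=C[C@H]12 | intermediate
43 | (5aS,6R,9S,9aS)-9-hydroxy-9-({[(2E)-2-(hydroxymethyl)-3-[(1S,6S)-3-(hydroxymethyl)-6-(propan-2-yl)cyclohex-2-en-1-yl]prop-2-enoyl]oxy}methyl)-1-oxo-6-(propan-2-yl)-1,3,5a,6,7,8,9,9a-octahydro-2-benzoxepine-4-carboxylic acid | CC(C)[C@H]1CC[C@@](O)(COC(=O)/C(=C/[C@@H]2C=C(CO)CC[C@H]2C(C)C)CO)[C@H]2C(=O)OCC(C(=O)O)=C[C@H]12 | target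

**Step count**

Total: 32 steps. Longest linear sequence: 20 steps (1–6, 8–18, 30–32). The ring-B branch is steps 19–29 and the selenium reagent is step 7.

**Steps most likely to fail, with fallbacks**

Step 15. The organometallic may deprotonate the 1,3-dicarbonyl unit of 20 to an unreactive enolate instead of adding to the ketone, or the tertiary alkoxide may fragment by retro-aldol cleavage. The fallback sets out from 20 and replaces the carbanion addition by a carbenoid addition under non-basic conditions. CH2I2 and SmI2 in THF (Imamoto–Molander iodomethylation, tolerant of easily enolised ketones) should give the 9-hydroxy-9-(iodomethyl) lactone F1. Zinc dust in acetic acid then removes iodide and hydroxyl by reductive β-elimination, which can only place the alkene at C1=CH2, and the route is rejoined at 22.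

Step 30. Once the boronate is cleaved, the free primary hydroxyl of 40 may attack the neighbouring lactone carbonyl (five-membered ring closure with opening of ring L) faster than it is acylated, and acylation at this neopentyl-type position may be slow. The fallback sets out from 25 and forms the ester by O-alkylation of the carboxylate instead of O-acylation of the alcohol. The diol released as in step 30 is treated at once with PPh3 and diisopropyl azodicarboxylate at 0 °C (Mitsunobu cyclodehydration; the tertiary oxygen displaces the activated primary one, so C1 keeps its configuration) to give the spiro-epoxide F2. Acid 38 with Cs2CO3 (catalytic) in DMF at 50 °C then opens F2 at its CH2, and the route is rejoined at 41.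

Step 10. The selenoxide elimination toward an oxygen-bearing carbon may be sluggish, and the ketene acetal may be protonated or hydrolysed (by PhSeOH or traces of water) to a hydroxy acetate before it rearranges. The fallback sets out from 9 and reaches the same ketene acetal another way. 1,1'-Carbonyldiimidazole in CH2Cl2 converts the diol into the cyclic carbonate F3. Carbonyl methylenation with (C5H5)2Ti(CH3)2 in toluene at 110 °C (Petasis reagent, known for cyclic carbonates) should give 15 in a neutral, selenium-free medium, which rearranges in the same flask, and the route is rejoined at 16.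

Further compounds
F1 | step 15 | (5aS,6R,9aS)-9-hydroxy-9-(iodomethyl)-4-{[(4-methoxyphenyl)methoxy]methyl}-6-(propan-2-yl)-5a,6,7,8,9,9a-hexahydro-2-benzoxepin-1(3H)-one (C9 epimers) | CC(C)[C@H]1CCC(O)(CI)[C@H]2C(=O)OCC(COCc3ccc(OC)cc3)=C[C@H]12
F2 | step 30 | spiro-epoxide of 40, (5aS,6R,9S,9aS)-1-oxo-6-(propan-2-yl)-spiro[1,3,5a,6,7,8,9,9a-octahydro-2-benzoxepine-9,2'-oxirane]-4-carbaldehyde | CC(C)[C@H]1CC[C@@]3(CO3)[C@H]2C(=O)OCC(C=O)=C[C@H]12
F3 | step 10 | (4S)-4-{[(4-methoxyphenyl)methoxy]methyl}-4-[(1E,3R)-4-methyl-3-({[tri(propan-2-yl)silyl]oxy}methyl)pent-1-en-1-yl]-1,3-dioxolan-2-one | O=C1OC[C@@](COCc2ccc(OC)cc2)(/C=C/[C@@H](C(C)C)CO[Si](C(C)C)(C(C)C)C(C)C)O1
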